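At 8.0 d the red flask, where substrate and partner react over free catalyst and a second catalyst, had read 29% at 3.00 d and 32% at 8.00 d. That rise of 3 percentage points stood against a scatter of 1.5 points, so I took their mean, 30.5%, as a plateau.

| setting | red | ochre | flask |
|---|---|---|---|
| substrate | 0.30 M | 0.30 M | 0.30 M |
| partner | 0.36 M | 0.36 M | 0.360 M |
| free catalyst | 30 mM | 30 mM | 30 mM |
| second catalyst | 6 mM | 4 mM | 6.0 mM |
| remark | the very flask that is asked about, followed so far | run made earlier |  |
| time |  |  | 8.0 d |

red run (percent of the substrate charged): time / d: target / % = 0.625: 20; 1.67: 28; 3.00: 29; 8.00: 32

ochre run (percent of the substrate charged): time / h: target / % = 4.00: 4; 8.00: 11; 20.0: 21; 50.0: 23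

(standard deviation of a reading: 1.5 percentage points)

- south: at 8.0 d add free catalyst, 100% of the amount charged, then wait 15 d
- north-east: at 8.0 d take out 90% of the target then present, then wait 15 d
- south-west: change nothing and wait 15 d more
- north: at 8.0 d add partner, 50.0% of the amount charged, then wait 15 d

- target, in percent of the substrate first charged, at 8.0 d
- the option that brings most further target ("none" if no option brings more than 2 percentage points) (south / north-east / south-west / north / none)
- target present, with what was taken out counted in, in percent of the substrate first charged, after south
- target present, with what was taken out counted in, in percent of the substrate first charged, after south-west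

- removed target is counted in
- "the catalyst" is free catalyst with its forms; second catalyst is a second catalyst
- additions bring no volume worth counting

Was it a true stop? I went to logarithms: the gap to that plateau shrank from 10 points at 0.625 d to 2.5 points at 1.67 d, a half-life of 0.505 d. By 8.0 d that half-life put the gap down 4.77 powers of ten, as an estimate. The second gap barely clears the scatter, but doubling the half-life still leaves 2.39 powers, so I expected waiting to add little.

What had faded? The ochre run differed in its second catalyst, 4 mM, and read 23% at 50.0 h. A dying catalyst could do that, but so could a partner that reaches target through the second catalyst while racing some unseen loss. I reckoned 25.4% for the red flask: this is the partner yield, target made per partner charged, and the ochre run gave 19.2%.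

The objection was plain: at one partner for each target, target had taken 0.0915 M of 0.360 M, so this view needs 74.6% of the partner lost unseen, which no reading shows. But it makes a testable bet. Adding 50.0% of the charge at the same yield should bring 15 points, and the 69.5% of substrate not yet target leaves room for that. I committed to north, with nothing from south.

The forecast gave 31% now, 34% after waiting, and differed from me on the choice: south, with 49% there, saying “Fresh free catalyst should restart the reaction”.

The flask gave 30.0% at 8.0 d.

    partner + second catalyst + intermediate → second catalyst + target (k = 0.0123 M⁻² s⁻¹)
    partner → decomposed reagent (k = 2.04 × 10⁻⁵ s⁻¹)
    partner + target → over-reaction product (k = 3.76 × 10⁻⁶ M⁻¹ s⁻¹)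
    substrate + partner → uncatalysed product (k = 1.11 × 10⁻⁵ M⁻¹ s⁻¹)
    substrate + free catalyst ⇌ free catalyst + intermediate (K = 2.30, k = 0.00138 M⁻¹ s⁻¹)

Waiting ended at 30.0%. The option that brought most was north, with 16 points where the partner yield had said 15 points, while south brought 0 points and stood at 30.0%, not 49%. At 8.00 d the red flask held 0% of its partner, the limiting reagent, and 100% of its free catalyst. A neighbouring flask, charged with 0.090 M of partner and otherwise the same, was due 7.62% of target at the red flask's yield. It gave 8.76% at 8.00 d, with 0% of its partner left.

The numbers in the tables are calculated with made-up constants; the scatter is artificial.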